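**Plan**

- Numbering: ring A is C1–C6 (C1 carries the bridging CH2, C3 the methyl, C5 the butanoyl group); ring B is C1'–C6' (C1' bridge, C2' OH, C3' butanoyl, C4' OH, C5' methyl, C6' OMe). Margaspidin has no stereocentre, so nothing stereochemical has to be controlled.
- Retrosynthesis: the two aryl–acyl bonds (C5–CO, C3'–CO) are cut first, then ring B at C4'–C5', C6'–C1' and C3'–C4' (a cyclobutenone plus 1-methoxypropyne), then the four-membered ring (ketene plus an ynol ether), then the bridge CH2–C(sp) bond.
- Enabling feature: in ring B the C5' methyl and the C6' methoxy are neighbours and lie next to the C4' hydroxyl, which is what 1-methoxypropyne leaves behind in a vinylketene benzannulation; C2'–O and the bridge-bearing C1' map onto C3 and C2 of a 3-alkoxy-2-(arylmethyl)cyclobutenone, and C3' emerges unsubstituted.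
- Forward: ring A comes intact from 2-methylphloroglucinol and is given its CH2 arm; an alkoxyacetylide is alkylated with it, ketene closes the cyclobutenone, the benzannulation builds ring B directly on the bridge, both butanoyl groups are put on the fully etherified diarylmethane, and one BCl3 step frees the five phenols.
- The cyclobutenone oxygen is carried as an isopropyl ether: it behaves like ethyl up to the benzannulation but is cleaved by BCl3 together with the benzyl ethers, whereas the C6' methyl ether stays.

Key step: step 9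

Remark: ketene is not sold as such; it is generated by pyrolysis of acetone, which splits off methane, so acetone is counted as the starting material of step 7.

**Route**

Step 1
Reactants: 1 2-methylbenzene-1,3,5-triol (2-methylphloroglucinol)
Product: 3 2,4,6-trihydroxy-3-methylbenzaldehyde, via aryl iminium chloride 2 (not isolated)
Conditions: POCl3 (1.1 equiv), DMF, EtOAc, 0 °C → rt; then H2O, 50 °C
Reagents that add atoms: N,N-dimethylformamide, CN(C)C=O; water, O
Why: Vilsmeier–Haack formylation, in which the chloroiminium ion attacks one of the two equivalent free ring carbons, the iminium salt 2 is too electron-poor to react a second time, and water hydrolyses it to the aldehyde.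

Step 2
Reactants: 3 2,4,6-trihydroxy-3-methylbenzaldehyde
Product: 4 2,4,6-tris(benzyloxy)-3-methylbenzaldehyde
Conditions: BnBr (3.6 equiv), K2CO3, DMF, 60 °C
Reagents that add atoms: benzyl bromide, BrCc1ccccc1
Why: Williamson ether synthesis, in which the formyl-deactivated phenolate in aprotic DMF should be alkylated on oxygen and not on the remaining ring carbon, and warming brings in the two hydrogen-bonded ortho hydroxyls as well.

Step 3
Reactants: 4 2,4,6-tris(benzyloxy)-3-methylbenzaldehyde
Product: 5 [2,4,6-tris(benzyloxy)-3-methylphenyl]methanol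
Conditions: NaBH4, THF–MeOH, 0 °C
Reagents that add atoms: none
Why: Hydride reduction of an aromatic aldehyde with NaBH4, to which the benzyl ethers are inert.

Step 4
Reactants: 5 [2,4,6-tris(benzyloxy)-3-methylphenyl]methanol
Product: 7 1,3,5-tris(benzyloxy)-2-(chloromethyl)-4-methylbenzene, via benzylic mesylate 6 (not isolated)
Conditions: MsCl, Et3N, CH2Cl2, −20 → 0 °C; cold NaHCO3 wash, solution used at once
Reagents that add atoms: methanesulfonyl chloride, CS(=O)(=O)Cl
Why: Sulfonylation gives mesylate 6, which the liberated chloride ion displaces at once (substitution at a trialkoxybenzylic carbon); because such halides ionise and self-alkylate easily, 7 is kept cold and dilute and carried on without chromatography.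

Step 5
Reactants: 8 propan-2-ol; 9 trichloroethene
Product: 11 (E)-1,2-dichloro-1-(propan-2-yloxy)ethene, via dichloroethyne 10 (not isolated)
Conditions: KH, THF, 0 °C; then 9, −50 °C → rt
Reagents that add atoms: none
Why: Base-induced loss of HCl from trichloroethene gives dichloroethyne 10, to which the alkoxide adds in an anti sense (the elimination–addition route to 1,2-dichlorovinyl ethers), and the resulting E geometry is of no consequence for the next step.

Step 6
Reactants: 11 (E)-1,2-dichloro-1-(propan-2-yloxy)ethene; 7 1,3,5-tris(benzyloxy)-2-(chloromethyl)-4-methylbenzene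
Product: 14 1,3,5-tris(benzyloxy)-2-methyl-4-[3-(propan-2-yloxy)prop-2-yn-1-yl]benzene, via chloroalkynyl ether 12 (not isolated), via lithium alkoxyacetylide 13 (not isolated)
Conditions: 11 (1.5 equiv), n-BuLi (2.1 equiv per 11), THF, −78 → −40 °C; then 7, DMPU, −78 → 0 °C
Reagents that add atoms: none
Why: n-BuLi eliminates HCl from 11 to chloroalkyne 12 and exchanges its chlorine for lithium to give acetylide 13, which the highly reactive benzylic chloride alkylates on carbon in the presence of DMPU (acetylide alkylation, SN2).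

Step 7
Reactants: 14 1,3,5-tris(benzyloxy)-2-methyl-4-[3-(propan-2-yloxy)prop-2-yn-1-yl]benzene; 15 acetone (propan-2-one)
Product: 17 3-(propan-2-yloxy)-2-{[2,4,6-tris(benzyloxy)-3-methylphenyl]methyl}cyclobut-2-en-1-one, via ketene 16 (not isolated)
Conditions: 15 pyrolysed at 700–750 °C (ketene lamp, glowing resistance wire), unchanged 15 condensed out, ketene stream passed into 14 in CH2Cl2, 0 °C → rt
Reagents that add atoms: none
Why: Pyrolysis of acetone splits off methane and delivers ketene 16, which undergoes a ketene–ynol ether [2+2] cycloaddition in which the nucleophilic alkyne carbon bearing the arylmethyl group bonds to the ketene carbonyl carbon, so that group ends at C2 and the isopropoxy group at C3 of the cyclobutenone, the orientation known for alkoxyalkynes and ketene.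

Step 8
Reactants: 18 2-chloro-1,1-dimethoxyethane (chloroacetaldehyde dimethyl acetal)
Product: 22 1-methoxyprop-1-yne, via chlorovinyl ether 19 (not isolated), via methoxyethyne 20 (not isolated), via sodium methoxyethynide 21 (not isolated)
Conditions: NaNH2 (3 equiv), liq. NH3, −33 °C; then MeI, −40 °C; distillation
Reagents that add atoms: iodomethane, CI
Why: Sodium amide removes methanol and then HCl from the acetal (through 19 and 20) and metalates the alkyne to 21, which is methylated on carbon in liquid ammonia, the standard preparation of 1-alkoxy-1-alkynes.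

Step 9
Reactants: 17 3-(propan-2-yloxy)-2-{[2,4,6-tris(benzyloxy)-3-methylphenyl]methyl}cyclobut-2-en-1-one; 22 1-methoxyprop-1-yne
Product: 27 3-methoxy-2-methyl-5-(propan-2-yloxy)-4-{[2,4,6-tris(benzyloxy)-3-methylphenyl]methyl}phenol, via vinylketene 23 (not isolated), via alkenylcyclobutenone 24 (not isolated), via dienylketene 25 (not isolated), via cyclohexadienone 26 (not isolated)
Conditions: 22 (3 equiv), toluene, sealed tube, 80 °C then 120 °C
Reagents that add atoms: none
Why: Heating opens cyclobutenone 17 by a 4π electrocyclic reaction to the (alkoxyvinyl)ketene 23, whose ketene C=C bond adds to the electron-rich alkyne 22 in a regioselective [2+2] cycloaddition to give 24; a second 4π opening gives dienylketene 25, which closes ring B by a thermal disrotatory 6π electrocyclisation (the C3'–C4' bond) to dienone 26, and this tautomerises to the phenol. The closest known reaction is the Danheiser benzannulation of cyclobutenones with alkoxyalkynes to resorcinol monoethers, and thermal vinylketene formation from alkoxy-substituted cyclobutenones is familiar from squarate-derived cyclobutenones. The selectivity needed is the orientation of the ketene–alkyne union: the methyl-bearing carbon of the ynol ether is its nucleophilic end and bonds to the electrophilic ketene carbonyl carbon (C4'–C5'), so the methoxy-bearing carbon joins the bridge-bearing carbon (C6'–C1') and the methoxy group ends para to the only unsubstituted carbon, C3'. A methyl ynol ether has no β-hydrogen for the retro-ene loss of alkene that higher alkyl ynol ethers undergo on heating, so 22 should survive the thermolysis, and its excess is meant to outrun ketene dimerisation. No stereocentre remains, because the quaternary centre of 24 is lost when that ring opens.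

Step 10
Reactants: 27 3-methoxy-2-methyl-5-(propan-2-yloxy)-4-{[2,4,6-tris(benzyloxy)-3-methylphenyl]methyl}phenol
Product: 28 1,3,5-tris(benzyloxy)-2-{[4-(benzyloxy)-2-methoxy-3-methyl-6-(propan-2-yloxy)phenyl]methyl}-4-methylbenzene
Conditions: BnBr, K2CO3, DMF, rt
Reagents that add atoms: benzyl bromide, BrCc1ccccc1
Why: Williamson benzylation of the single, only moderately hindered phenol, which turns ring B into a trialkoxybenzene like ring A and rules out O-acylation in the next step.

Step 11
Reactants: 28 1,3,5-tris(benzyloxy)-2-{[4-(benzyloxy)-2-methoxy-3-methyl-6-(propan-2-yloxy)phenyl]methyl}-4-methylbenzene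
Product: 29 1-[2,4,6-tris(benzyloxy)-3-{[4-(benzyloxy)-3-butanoyl-6-methoxy-5-methyl-2-(propan-2-yloxy)phenyl]methyl}-5-methylphenyl]butan-1-one
Conditions: butanoic acid (6 equiv), (CF3CO)2O (6 equiv), CH2Cl2, 0 °C → rt
Reagents that add atoms: butanoic acid, CCCC(=O)O
Why: Friedel–Crafts acylation by the mixed butanoic trifluoroacetic anhydride, in which each ring offers exactly one unsubstituted carbon (flanked by two alkoxy groups and para to a third), so no regiochemical choice arises, and the metal-free, weakly acidic medium should spare the benzyl and isopropyl ethers and the acid-sensitive diarylmethane bridge.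

Step 12
Reactants: 29 1-[2,4,6-tris(benzyloxy)-3-{[4-(benzyloxy)-3-butanoyl-6-methoxy-5-methyl-2-(propan-2-yloxy)phenyl]methyl}-5-methylphenyl]butan-1-one
Product: 30 margaspidin
Conditions: BCl3 (12 equiv), C6HMe5 (15 equiv), CH2Cl2, −78 → 0 °C; then MeOH
Reagents that add atoms: none
Why: Lewis acid ether cleavage, in which BCl3 with pentamethylbenzene as cation scavenger removes the four aryl benzyl ethers at −78 °C and the secondary isopropyl ether on warming to 0 °C, while the C6' methyl ether, which cannot ionise and is not chelated to a carbonyl group, should remain.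

**Compound list**

1 | 2-methylbenzene-1,3,5-triol (2-methylphloroglucinol) | Cc1c(O)cc(O)cc1O | starting material
2 | [(2,4,6-trihydroxy-3-methylphenyl)methylidene]dimethylazanium chloride | C[N+](C)=Cc1c(O)c(C)c(O)cc1O.[Cl-] | intermediate
3 | 2,4,6-trihydroxy-3-methylbenzaldehyde | O=Cc1c(O)c(C)c(O)cc1O | intermediate
4 | 2,4,6-tris(benzyloxy)-3-methylbenzaldehyde | O=Cc1c(OCc2ccccc2)c(C)c(OCc2ccccc2)cc1OCc1ccccc1 | intermediate
5 | [2,4,6-tris(benzyloxy)-3-methylphenyl]methanol | OCc1c(OCc2ccccc2)c(C)c(OCc2ccccc2)cc1OCc1ccccc1 | intermediate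
6 | [2,4,6-tris(benzyloxy)-3-methylphenyl]methyl methanesulfonate | CS(=O)(=O)OCc1c(OCc2ccccc2)c(C)c(OCc2ccccc2)cc1OCc1ccccc1 | intermediate
7 | 1,3,5-tris(benzyloxy)-2-(chloromethyl)-4-methylbenzene | ClCc1c(OCc2ccccc2)c(C)c(OCc2ccccc2)cc1OCc1ccccc1 | intermediate
8 | propan-2-ol | CC(C)O | starting material
9 | trichloroethene | ClC=C(Cl)Cl | starting material
10 | dichloroethyne | ClC#CCl | intermediate
11 | (E)-1,2-dichloro-1-(propan-2-yloxy)ethene | CC(C)O/C(Cl)=C\Cl | intermediate
12 | 1-chloro-2-(propan-2-yloxy)ethyne | CC(C)OC#CCl | intermediate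
13 | lithium (propan-2-yloxy)ethynide | [Li]C#COC(C)C | intermediate
14 | 1,3,5-tris(benzyloxy)-2-methyl-4-[3-(propan-2-yloxy)prop-2-yn-1-yl]benzene | CC(C)OC#CCc1c(OCc2ccccc2)cc(OCc2ccccc2)c(C)c1OCc1ccccc1 | intermediate
15 | acetone (propan-2-one) | CC(C)=O | starting material
16 | ketene (ethenone) | C=C=O | intermediate
17 | 3-(propan-2-yloxy)-2-{[2,4,6-tris(benzyloxy)-3-methylphenyl]methyl}cyclobut-2-en-1-one | CC(C)OC1=C(Cc2c(OCc3ccccc3)cc(OCc3ccccc3)c(C)c2OCc2ccccc2)C(=O)C1 | intermediate
18 | 2-chloro-1,1-dimethoxyethane | COC(CCl)OC | starting material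
19 | 1-chloro-2-methoxyethene (E/Z mixture) | COC=CCl | intermediate
20 | methoxyethyne | COC#C | intermediate
21 | sodium methoxyethynide | [Na]C#COC | intermediate
22 | 1-methoxyprop-1-yne | CC#COC | intermediate
23 | 3-(propan-2-yloxy)-2-{[2,4,6-tris(benzyloxy)-3-methylphenyl]methyl}buta-1,3-dien-1-one | C=C(OC(C)C)C(=C=O)Cc1c(OCc2ccccc2)cc(OCc2ccccc2)c(C)c1OCc1ccccc1 | intermediate
24 | 3-methoxy-2-methyl-4-[1-(propan-2-yloxy)ethenyl]-4-{[2,4,6-tris(benzyloxy)-3-methylphenyl]methyl}cyclobut-2-en-1-one (racemic) | COC1=C(C)C(=O)C1(Cc1c(OCc2ccccc2)cc(OCc2ccccc2)c(C)c1OCc1ccccc1)C(=C)OC(C)C | intermediate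
25 | (3E)-3-methoxy-2-methyl-5-(propan-2-yloxy)-4-{[2,4,6-tris(benzyloxy)-3-methylphenyl]methyl}hexa-1,3,5-trien-1-one | C=C(OC(C)C)/C(Cc1c(OCc2ccccc2)cc(OCc2ccccc2)c(C)c1OCc1ccccc1)=C(\C(C)=C=O)OC | intermediate
26 | 3-methoxy-2-methyl-5-(propan-2-yloxy)-4-{[2,4,6-tris(benzyloxy)-3-methylphenyl]methyl}cyclohexa-2,4-dien-1-one | COC1=C(C)C(=O)CC(OC(C)C)=C1Cc1c(OCc2ccccc2)cc(OCc2ccccc2)c(C)c1OCc1ccccc1 | intermediate
27 | 3-methoxy-2-methyl-5-(propan-2-yloxy)-4-{[2,4,6-tris(benzyloxy)-3-methylphenyl]methyl}phenol | CC(C)Oc1cc(O)c(C)c(OC)c1Cc1c(OCc2ccccc2)cc(OCc2ccccc2)c(C)c1OCc1ccccc1 | intermediate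
28 | 1,3,5-tris(benzyloxy)-2-{[4-(benzyloxy)-2-methoxy-3-methyl-6-(propan-2-yloxy)phenyl]methyl}-4-methylbenzene | CC(C)Oc1cc(OCc2ccccc2)c(C)c(OC)c1Cc1c(OCc2ccccc2)cc(OCc2ccccc2)c(C)c1OCc1ccccc1 | intermediate
29 | 1-[2,4,6-tris(benzyloxy)-3-{[4-(benzyloxy)-3-butanoyl-6-methoxy-5-methyl-2-(propan-2-yloxy)phenyl]methyl}-5-methylphenyl]butan-1-one | CC(C)Oc1c(C(=O)CCC)c(OCc2ccccc2)c(C)c(OC)c1Cc1c(OCc2ccccc2)c(C(=O)CCC)c(OCc2ccccc2)c(C)c1OCc1ccccc1 | intermediate
30 | margaspidin, 1-{3-[(3-butanoyl-2,4-dihydroxy-6-methoxy-5-methylphenyl)methyl]-2,4,6-trihydroxy-5-methylphenyl}butan-1-one | CCCC(=O)c1c(O)c(C)c(O)c(Cc2c(O)c(C(=O)CCC)c(O)c(C)c2OC)c1O | target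

**Step count and risks**

Total step count: 12. Longest linear sequence: 10 steps (steps 1, 2, 3, 4, 6, 7, 9, 10, 11, 12); steps 5 and 8 prepare the two small alkyne partners.

Steps most likely to fail:

Step 9. The vinylogous ester character of the 3-alkoxycyclobutenone may slow the first 4π ring opening so much that decomposition of 17, or dimerisation of the small stationary amount of ketene 23, overtakes the union with 22. The fallback makes the same ketene 23 at room temperature by photochemical Wolff rearrangement of a diazo ketone. It sets out from chloride 7 and uses 22 unchanged. Isopropyl vinyl ether is lithiated (t-BuLi, THF) and acetylated with N-methoxy-N-methylacetamide to give 3-(propan-2-yloxy)but-3-en-2-one F1. Its lithium enolate (LiN(iPr)2, THF, −78 °C) is alkylated with 7 to give 2-(propan-2-yloxy)-5-[2,4,6-tris(benzyloxy)-3-methylphenyl]pent-1-en-3-one F2. Trifluoroacetylation (LiN(SiMe3)2, CF3CO2CH2CF3) gives 1,1,1-trifluoro-5-(propan-2-yloxy)-3-{[2,4,6-tris(benzyloxy)-3-methylphenyl]methyl}hex-5-ene-2,4-dione F3. Diazo transfer with methanesulfonyl azide and Et3N in aqueous MeCN, with loss of the trifluoroacetyl group, gives 4-diazo-2-(propan-2-yloxy)-5-[2,4,6-tris(benzyloxy)-3-methylphenyl]pent-1-en-3-one F4. Irradiation of F4 through Pyrex in 1,2-dichloroethane with 22 present, followed by heating, should pass through 23 to 26 and come back to the route at phenol 27.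

Step 11. The acylating agent may attack the bridge-bearing ipso carbons with loss of a trialkoxybenzyl cation (cleavage of the diarylmethane), or the reaction may stall after one acylation because the last free position of each ring is crowded by two alkoxy groups. The fallback sets out from 28 and brings in the two carbons as aldehydes with the small Vilsmeier electrophile. POCl3/DMF at 60 °C, then aqueous NaOAc, should give 2,4,6-tris(benzyloxy)-3-{[4-(benzyloxy)-3-formyl-6-methoxy-5-methyl-2-(propan-2-yloxy)phenyl]methyl}-5-methylbenzaldehyde F5. Addition of n-PrMgBr (THF, 0 °C) gives 1-[2,4,6-tris(benzyloxy)-3-{[4-(benzyloxy)-3-(1-hydroxybutyl)-6-methoxy-5-methyl-2-(propan-2-yloxy)phenyl]methyl}-5-methylphenyl]butan-1-ol F6 as a mixture of diastereomers, which is of no consequence. Oxidation of both carbinols with Dess–Martin periodinane (CH2Cl2, NaHCO3) comes back to the route at diketone 29.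

Step 7. Ketene may condense with itself to diketene and oligomers faster than it adds to the hindered internal ynol ether 14, and 14 may hydrolyse or polymerise during the long gas feed. The fallback sets out from 14 and uses the far more electrophilic dichloroketene F7, made in the flask from trichloroacetyl chloride and Zn–Cu couple in Et2O/DME. It should add with the same orientation to give 4,4-dichloro-3-(propan-2-yloxy)-2-{[2,4,6-tris(benzyloxy)-3-methylphenyl]methyl}cyclobut-2-en-1-one F8. Reductive removal of both chlorines with zinc dust, AcOH and TMEDA in EtOH comes back to the route at cyclobutenone 17.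

Further compounds
F1 | step 9 | 3-(propan-2-yloxy)but-3-en-2-one | CC(=O)C(=C)OC(C)C
F2 | step 9 | 2-(propan-2-yloxy)-5-[2,4,6-tris(benzyloxy)-3-methylphenyl]pent-1-en-3-one | C=C(OC(C)C)C(=O)CCc1c(OCc2ccccc2)cc(OCc2ccccc2)c(C)c1OCc1ccccc1
F3 | step 9 | 1,1,1-trifluoro-5-(propan-2-yloxy)-3-{[2,4,6-tris(benzyloxy)-3-methylphenyl]methyl}hex-5-ene-2,4-dione (racemic) | C=C(OC(C)C)C(=O)C(Cc1c(OCc2ccccc2)cc(OCc2ccccc2)c(C)c1OCc1ccccc1)C(=O)C(F)(F)F
F4 | step 9 | 4-diazo-2-(propan-2-yloxy)-5-[2,4,6-tris(benzyloxy)-3-methylphenyl]pent-1-en-3-one | C=C(OC(C)C)C(=O)C(=[N+]=[N-])Cc1c(OCc2ccccc2)cc(OCc2ccccc2)c(C)c1OCc1ccccc1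
F5 | step 11 | 2,4,6-tris(benzyloxy)-3-{[4-(benzyloxy)-3-formyl-6-methoxy-5-methyl-2-(propan-2-yloxy)phenyl]methyl}-5-methylbenzaldehyde | CC(C)Oc1c(C=O)c(OCc2ccccc2)c(C)c(OC)c1Cc1c(OCc2ccccc2)c(C=O)c(OCc2ccccc2)c(C)c1OCc1ccccc1
F6 | step 11 | 1-[2,4,6-tris(benzyloxy)-3-{[4-(benzyloxy)-3-(1-hydroxybutyl)-6-methoxy-5-methyl-2-(propan-2-yloxy)phenyl]methyl}-5-methylphenyl]butan-1-ol (mixture of diastereomers) | CC(C)Oc1c(C(O)CCC)c(OCc2ccccc2)c(C)c(OC)c1Cc1c(OCc2ccccc2)c(C(O)CCC)c(OCc2ccccc2)c(C)c1OCc1ccccc1
F7 | step 7 | dichloroketene (2,2-dichloroethenone) | ClC(Cl)=C=O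
F8 | step 7 | 4,4-dichloro-3-(propan-2-yloxy)-2-{[2,4,6-tris(benzyloxy)-3-methylphenyl]methyl}cyclobut-2-en-1-one | CC(C)OC1=C(Cc2c(OCc3ccccc3)cc(OCc3ccccc3)c(C)c2OCc2ccccc2)C(=O)C1(Cl)Cl
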